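If you count the fraction of substrate left and not the fraction made, a first-order loss becomes a sum. Take Θ, the ln of charged over present c(substrate): it is the optical depth of the flask, the pseudo-first-order rate integrated over time.

| flask | substrate | reagent | remark | time |
|---|---|---|---|---|
| winter | 0.16 M | 1.2 M (in portions, 2) | run made earlier; portions every 3.0 h |  |
| autumn | 0.36 M | 1.2 M (in portions, 2) | run made earlier; portions every 3.0 h |  |
| summer | 0.24 M | 0.60 M (in portions, 2) | run made earlier; portions every 3.0 h |  |
| flask | 0.24 M | 1.20 M (in portions, 2) | the portions of reagent follow each other after 3.0 h, the first at the start | 30 h |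

| run | time / h | bis adduct / % | substrate / % |
|---|---|---|---|
| winter | 1.33 | 0 | 93 |
| winter | 3.00 | 6 | 85 |
| winter | 8.00 | 19 | 62 |
| winter | 20.0 | 29 | 33 |
| autumn | 5.00 | 11 | 71 |
| autumn | 10.0 | 19 | 48 |
| autumn | 15.0 | 24 | 37 |
| autumn | 20.0 | 25 | 24 |
| summer | 2.50 | 4 | 97 |
| summer | 6.00 | 5 | 78 |
| summer | 12.0 | 15 | 59 |
| summer | 20.0 | 21 | 45 |

(readings scatter by 2 percentage points)

- the state of affairs at 30 h: stopped, and by what, or still going (it is still moving / forward and back rates have come level / the reagent has run out first / all of the substrate has reacted)
- bis adduct at 30 h, in percent of the substrate charged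

At 20.0 h the winter run stands at Θ = 1.11 and the autumn run at 1.43, so with equal reagent Θ is larger for the larger substrate charge. The winter run's Θ per hour is 0.0598 h⁻¹ at 8.00 h and 0.0555 h⁻¹ at 20.0 h, nearly steady, so I scale with time. The flask's charge lies 0.400 of the way from winter to autumn, which gives Θ at 30 h = 1.85. My reckoning therefore has substrate falling from 39.7% at half time to 15.7%, so the flask is still moving.

Is one number enough? The autumn run reads 24% bis adduct at Θ = 0.994 and 25% at 1.43, on either side of the winter run's 1.11, where the reading is 29%; that gap of at least 4 percentage points stands against a scatter of 2 points. It is not, so I interpolate the bis adduct readings at 20.0 h by the same fraction and get 27.4% for that time. The readings end there, but the autumn run gained 1 point from 15.0 h to 20.0 h, so I carry that level forward to 30 h as a rough estimate.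

The forecast says it is still moving, with bis adduct at 26%, where “I expect a broad maximum”. The flask gives it is still moving, with 28.9% bis adduct and 17% substrate left, so Θ = 1.77 against my 1.85.

    2 reagent → homo dimer (k = 0.00160 L mol⁻¹ min⁻¹)
    reagent + bis adduct → tris adduct + by-product (k = 0.00160 L mol⁻¹ min⁻¹)
    substrate + reagent → mono adduct + by-product (k = 0.00160 L mol⁻¹ min⁻¹)
    reagent + mono adduct → bis adduct + by-product (k = 0.00620 L mol⁻¹ min⁻¹)
    substrate + by-product → side product (k = 0.00330 L mol⁻¹ min⁻¹)
    reagent + tris adduct → tetra adduct + by-product (k = 1.40 × 10⁻⁴ L mol⁻¹ min⁻¹)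

At the whole reagent charge, the half-life of bis adduct toward tris adduct is 6.0 h, shorter than the 30 h of the flask. The flask holds 14.0% tris adduct at 30.0 h, and left to 300 h it holds 24.9% bis adduct. For the neighbour flask with 0.14 M substrate, the same scaling gives Θ = 1.62, or 19.9% left. That neighbour computes to 20.9% left, with 30.7% bis adduct.

The earlier runs and the new flask come from a simulation with constants of no real substance; the scatter is artificial.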